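The route rests on cutting two bonds of a sacrificial pyran, Cc–Ca and O7–Cx (Cc = methine on flavan C8 bearing pyrogallol ring B'; Ca = CH–O-gallate; Cx = chain CH2 on phloroglucinol ring A'). The feature exploited is that phenol O7 of flavan ring D is ortho to C8: a perbenzylated flavan 3-gallate with free 7-OH and an 8-[aryl(hydroxy)methyl] group becomes an ortho-quinone methide, and one chiral phosphoric acid-catalysed [4+2] with the (E)-enol gallate of ring A' acetaldehyde joins the halves, installs the second gallate and sets Cc and Ca. The O7–Cx bond, benzylic to ring A', is then cleaved reductively before global debenzylation.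

Key step: step 12

Assumption: the sense of induction of the phosphoric acid on this chiral substrate cannot be predicted with certainty; the matched antipode is to be settled by running both.

Step 1
Reactants: 1 (−)-epigallocatechin
Product: 2 5,7,3',4',5'-penta-O-benzyl-(−)-epigallocatechin
Conditions: BnBr (5.5 equiv), K2CO3, DMF, 0 °C to rt
Reagents that add atoms: benzyl bromide, BrCc1ccccc1
Why: Williamson etherification: K2CO3 ionises the five phenols but not the secondary alcohol at C3, so only phenolic oxygen is benzylated and the 2R,3R centres are untouched.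

Step 2
Reactants: 2 5,7,3',4',5'-penta-O-benzyl-(−)-epigallocatechin
Product: 3 8-bromo-5,7,3',4',5'-penta-O-benzyl-(−)-epigallocatechin
Conditions: NBS (1.0 equiv), CH2Cl2, −78 °C to rt
Reagents that add atoms: N-bromosuccinimide, O=C1CCC(=O)N1Br
Why: Electrophilic aromatic bromination: ring D is the most electron-rich arene and reacts at C8, which is para to O5 and less screened than C6, which lies between two benzyloxy groups.

Step 3
Reactants: 4 3,4,5-tris(benzyloxy)benzoic acid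
Product: 6 N-methoxy-N-methyl-3,4,5-tris(benzyloxy)benzamide, via acyl imidazole 5 (not isolated)
Conditions: CDI, CH2Cl2, rt; then MeNH(OMe)·HCl, rt
Reagents that add atoms: N,O-dimethylhydroxylamine hydrochloride, CNOC.Cl
Why: Amide formation through the acyl imidazole (carbonyldiimidazole activation), which needs no acid chloride and leaves the benzyl ethers alone.

Step 4
Reactants: 3 8-bromo-5,7,3',4',5'-penta-O-benzyl-(−)-epigallocatechin; 6 N-methoxy-N-methyl-3,4,5-tris(benzyloxy)benzamide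
Product: 9 8-[3,4,5-tris(benzyloxy)benzoyl]-5,7,3',4',5'-penta-O-benzyl-(−)-epigallocatechin (3-OH free), via 8-lithio flavan 3-olate 7 (not isolated), via lithium hemiaminal adduct 8 (not isolated)
Conditions: MeLi (1.05 equiv), THF, −78 °C; t-BuLi (2.1 equiv), −78 °C; then 6, −78 to 0 °C; H2O
Reagents that add atoms: none
Why: Bromine–lithium exchange followed by Weinreb ketone synthesis: the C3 hydroxyl is first turned into its lithium alkoxide so that no protecting group is needed, exchange at C8 is fast at −78 °C, and the chelated adduct 8 gives the diaryl ketone only on work-up, which rules out over-addition.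

Step 5
Reactants: 9 8-[3,4,5-tris(benzyloxy)benzoyl]-5,7,3',4',5'-penta-O-benzyl-(−)-epigallocatechin; 4 3,4,5-tris(benzyloxy)benzoic acid
Product: 10 (2R,3R)-5,7-bis(benzyloxy)-8-[3,4,5-tris(benzyloxy)benzoyl]-2-[3,4,5-tris(benzyloxy)phenyl]chroman-3-yl 3,4,5-tris(benzyloxy)benzoate
Conditions: DCC, DMAP (cat.), CH2Cl2, rt
Reagents that add atoms: none
Why: Steglich esterification of the only free hydroxyl, the C3 alcohol, whose C–O bond is not broken, so the configuration at C3 is kept.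

Step 6
Reactants: 10 (2R,3R)-5,7-bis(benzyloxy)-8-[3,4,5-tris(benzyloxy)benzoyl]-2-[3,4,5-tris(benzyloxy)phenyl]chroman-3-yl 3,4,5-tris(benzyloxy)benzoate
Product: 11 (2R,3R)-5-(benzyloxy)-7-hydroxy-8-[3,4,5-tris(benzyloxy)benzoyl]-2-[3,4,5-tris(benzyloxy)phenyl]chroman-3-yl 3,4,5-tris(benzyloxy)benzoate
Conditions: MgBr2·OEt2 (3 equiv), toluene/Et2O, 60 °C; then H2O
Reagents that add atoms: none
Why: Chelation-controlled ether cleavage: magnesium is held between the C8 ketone oxygen and O7, the only benzylated oxygen ortho to a carbonyl group, and bromide removes that benzyl group in an SN2 step while the ten remaining benzyl ethers and the ester stay inert.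

Step 7
Reactants: 11 (2R,3R)-5-(benzyloxy)-7-hydroxy-8-[3,4,5-tris(benzyloxy)benzoyl]-2-[3,4,5-tris(benzyloxy)phenyl]chroman-3-yl 3,4,5-tris(benzyloxy)benzoate
Product: 12 (2R,3R)-5-(benzyloxy)-7-hydroxy-8-{hydroxy[3,4,5-tris(benzyloxy)phenyl]methyl}-2-[3,4,5-tris(benzyloxy)phenyl]chroman-3-yl 3,4,5-tris(benzyloxy)benzoate (both carbinol epimers)
Conditions: NaBH4, THF/EtOH, 0 °C; pH 7 buffer; used without chromatography
Reagents that add atoms: none
Why: Hydride reduction of the diaryl ketone by NaBH4, which does not attack the benzoate ester; the new carbinol centre forms as both epimers, which is of no consequence because it becomes trigonal in step 12.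

Step 8
Reactants: 13 1,3,5-tris(benzyloxy)benzene
Product: 15 2,4,6-tris(benzyloxy)benzaldehyde, via benzylidene iminium chloride 14 (not isolated)
Conditions: POCl3, DMF, 0 °C to rt; then H2O
Reagents that add atoms: N,N-dimethylformamide, CN(C)C=O; water, O
Why: Vilsmeier–Haack formylation of a threefold symmetric, strongly activated arene, for which all ring positions are equivalent and the first formyl group deactivates the ring against a second.

Step 9
Reactants: 15 2,4,6-tris(benzyloxy)benzaldehyde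
Product: 16 4,4,5,5-tetramethyl-2-{(E)-2-[2,4,6-tris(benzyloxy)phenyl]ethenyl}-1,3,2-dioxaborolane
Conditions: CH2(Bpin)2, lithium 2,2,6,6-tetramethylpiperidide, THF, 0 °C; then 15, −78 °C to rt
Reagents that add atoms: bis(4,4,5,5-tetramethyl-1,3,2-dioxaborolan-2-yl)methane, CC1(C)OB(CB2OC(C)(C)C(C)(C)O2)OC1(C)C
Why: Boron–Wittig olefination: the lithiated geminal bis(boronate) adds to the aldehyde and elimination of the boron–oxygen pair gives the alkenyl boronate with aryl and boryl groups trans, which fixes the E geometry.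

Step 10
Reactants: 16 4,4,5,5-tetramethyl-2-{(E)-2-[2,4,6-tris(benzyloxy)phenyl]ethenyl}-1,3,2-dioxaborolane
Product: 17 potassium trifluoro{(E)-2-[2,4,6-tris(benzyloxy)phenyl]ethenyl}borate
Conditions: KHF2, MeOH/H2O, rt
Reagents that add atoms: potassium hydrogen difluoride, [K+].[F-].F
Why: Ligand exchange at boron (pinacol boronate to trifluoroborate salt) that does not involve the alkene, so the E geometry is retained.

Step 11
Reactants: 17 potassium trifluoro{(E)-2-[2,4,6-tris(benzyloxy)phenyl]ethenyl}borate; 4 3,4,5-tris(benzyloxy)benzoic acid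
Product: 18 (E)-2-[2,4,6-tris(benzyloxy)phenyl]ethenyl 3,4,5-tris(benzyloxy)benzoate
Conditions: CuBr (10 mol %), DMAP, 4 Å MS, O2 (1 atm), MeCN, 40 °C
Reagents that add atoms: none
Why: Copper-catalysed oxidative C–O coupling of an alkenyl trifluoroborate with a carboxylic acid (Chan–Lam type), in which the alkenyl group is transferred with retention and the E enol ester results.

Step 12
Reactants: 12 (2R,3R)-5-(benzyloxy)-7-hydroxy-8-{hydroxy[3,4,5-tris(benzyloxy)phenyl]methyl}-2-[3,4,5-tris(benzyloxy)phenyl]chroman-3-yl 3,4,5-tris(benzyloxy)benzoate (both carbinol epimers); 18 (E)-2-[2,4,6-tris(benzyloxy)phenyl]ethenyl 3,4,5-tris(benzyloxy)benzoate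
Product: 20 cycloadduct (flavan 3-gallate fused at O7/C8 to the pyran O7–Cx–Ca–Cc; Cx R/Ca S/Cc R; 2,3-trans-3,4-trans), via ortho-quinone methide 19 (not isolated)
Conditions: 3,3'-bis(2,4,6-triisopropylphenyl)-1,1'-binaphthyl-2,2'-diyl hydrogen phosphate (10 mol %, whichever enantiomer leads to 20), 18 (2 equiv), 5 Å MS, toluene, −20 °C to rt, slow addition of 12
Reagents that add atoms: none
Why: Proposed new method: the phosphoric acid dehydrates 12 to the E-configured ortho-quinone methide 19 (C7=O, C8=Cc), hydrogen-bonded through its carbonyl oxygen to the phosphate, and Ca of 18 attacks Cc because only this orientation places the developing positive charge on Cx, where ring A' stabilises it far better than an acyloxy oxygen could at Ca, after which O7 collapses onto Cx. The closest known reaction type is the chiral phosphoric acid-catalysed inverse-demand oxa-[4+2] cycloaddition of in situ ortho-quinone methides with electron-rich styrenes, which has not been shown for a β-acyloxystyrene, whose ester oxygen lowers the nucleophilicity of the attacking carbon. The single new ring, the six-membered pyran O7–Cx–Ca–Cc–C8–C7, closes by an asynchronous [4+2] that in its stepwise limit is a 6-exo-trig capture of the Cx benzylic cation by the phenol oxygen. Of the three new stereocentres, Cx/Ca trans is fixed by suprafacial addition to the E alkene, Ca/Cc trans by the transition state with ring A' endo and the acyloxy group exo to the methide aryl (all-equatorial product), and the absolute configuration at Cc by the chiral phosphate pocket acting together with the C2 aryl and C3 gallate of the flavan. The step needs Ca-to-Cc regioselectivity, secured by the trialkoxybenzyl cation, and chemoselectivity for the alkene over Friedel–Crafts attack by aromatic carbons, secured by the flanking benzyloxy groups at the free positions of ring A', by excess 18 and by keeping 12 dilute.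

Step 13
Reactants: 20 cycloadduct (flavan 3-gallate fused at O7/C8 to the pyran O7–Cx–Ca–Cc)
Product: 22 (2R,3R)-5-(benzyloxy)-7-hydroxy-8-{(1R,2R)-2-{[3,4,5-tris(benzyloxy)benzoyl]oxy}-3-[2,4,6-tris(benzyloxy)phenyl]-1-[3,4,5-tris(benzyloxy)phenyl]propyl}-2-[3,4,5-tris(benzyloxy)phenyl]chroman-3-yl 3,4,5-tris(benzyloxy)benzoate, via trialkoxybenzyl cation 21 (not isolated)
Conditions: Et3SiH (5 equiv), CF3CO2H (5 equiv), CH2Cl2, −40 to 0 °C; then H2O
Reagents that add atoms: none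
Why: Ionic hydrogenation of a benzylic aryl ether: the O7–Cx bond ionises selectively because Cx carries the 2,4,6-tris(benzyloxy)phenyl ring, whereas flavan C2 is flanked by a less donating 3,4,5-trioxygenated ring and an acyloxy carbon, and the silane reduces cation 21 to the CH2 group without touching Ca or Cc.

Step 14
Reactants: 22 (2R,3R)-5-(benzyloxy)-7-hydroxy-8-{(1R,2R)-2-{[3,4,5-tris(benzyloxy)benzoyl]oxy}-3-[2,4,6-tris(benzyloxy)phenyl]-1-[3,4,5-tris(benzyloxy)phenyl]propyl}-2-[3,4,5-tris(benzyloxy)phenyl]chroman-3-yl 3,4,5-tris(benzyloxy)benzoate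
Product: 23 CNP0155034.2
Conditions: H2 (1 atm), Pd(OH)2/C, THF/MeOH, rt
Reagents that add atoms: none
Why: Catalytic hydrogenolysis of the sixteen benzyl aryl ethers, under which the esters, the flavan O1–C2 bond and the four stereocentres are stable.

Compound list

1 | (−)-epigallocatechin, (2R,3R)-2-(3,4,5-trihydroxyphenyl)chroman-3,5,7-triol | Oc1cc(O)c2c(c1)O[C@H](c1cc(O)c(O)c(O)c1)[C@H](O)C2 | starting material

2 | 5,7,3',4',5'-penta-O-benzyl-(−)-epigallocatechin, (2R,3R)-5,7-bis(benzyloxy)-2-[3,4,5-tris(benzyloxy)phenyl]chroman-3-ol | O(Cc3ccccc3)c1cc(OCc3ccccc3)c2c(c1)O[C@H](c1cc(OCc3ccccc3)c(OCc3ccccc3)c(OCc3ccccc3)c1)[C@H](O)C2 | intermediate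

3 | (2R,3R)-5,7-bis(benzyloxy)-8-bromo-2-[3,4,5-tris(benzyloxy)phenyl]chroman-3-ol | Brc1c(OCc3ccccc3)cc(OCc3ccccc3)c2c1O[C@H](c1cc(OCc3ccccc3)c(OCc3ccccc3)c(OCc3ccccc3)c1)[C@H](O)C2 | intermediate

4 | 3,4,5-tris(benzyloxy)benzoic acid | O=C(O)c1cc(OCc2ccccc2)c(OCc2ccccc2)c(OCc2ccccc2)c1 | starting material

5 | 1-[3,4,5-tris(benzyloxy)benzoyl]-1H-imidazole | O=C(n1ccnc1)c1cc(OCc2ccccc2)c(OCc2ccccc2)c(OCc2ccccc2)c1 | intermediate (not isolated)

6 | N-methoxy-N-methyl-3,4,5-tris(benzyloxy)benzamide | CON(C)C(=O)c1cc(OCc2ccccc2)c(OCc2ccccc2)c(OCc2ccccc2)c1 | intermediate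

7 | lithium (2R,3R)-5,7-bis(benzyloxy)-8-lithio-2-[3,4,5-tris(benzyloxy)phenyl]chroman-3-olate | [Li]c1c(OCc3ccccc3)cc(OCc3ccccc3)c2c1O[C@H](c1cc(OCc3ccccc3)c(OCc3ccccc3)c(OCc3ccccc3)c1)[C@H](O[Li])C2 | intermediate (not isolated)

8 | dilithium hemiaminal adduct of 7 and 6 (C8–C(OLi)(NMeOMe)–aryl, 3-OLi) | [Li]OC(N(C)OC)(c1cc(OCc3ccccc3)c(OCc3ccccc3)c(OCc3ccccc3)c1)c1c(OCc3ccccc3)cc(OCc3ccccc3)c2c1O[C@H](c1cc(OCc3ccccc3)c(OCc3ccccc3)c(OCc3ccccc3)c1)[C@H](O[Li])C2 | intermediate (not isolated)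

9 | [(2R,3R)-5,7-bis(benzyloxy)-3-hydroxy-2-[3,4,5-tris(benzyloxy)phenyl]chroman-8-yl][3,4,5-tris(benzyloxy)phenyl]methanone | O=C(c1cc(OCc3ccccc3)c(OCc3ccccc3)c(OCc3ccccc3)c1)c1c(OCc3ccccc3)cc(OCc3ccccc3)c2c1O[C@H](c1cc(OCc3ccccc3)c(OCc3ccccc3)c(OCc3ccccc3)c1)[C@H](O)C2 | intermediate

10 | (2R,3R)-5,7-bis(benzyloxy)-8-[3,4,5-tris(benzyloxy)benzoyl]-2-[3,4,5-tris(benzyloxy)phenyl]chroman-3-yl 3,4,5-tris(benzyloxy)benzoate | O=C(c1cc(OCc3ccccc3)c(OCc3ccccc3)c(OCc3ccccc3)c1)c1c(OCc3ccccc3)cc(OCc3ccccc3)c2c1O[C@H](c1cc(OCc3ccccc3)c(OCc3ccccc3)c(OCc3ccccc3)c1)[C@H](OC(=O)c1cc(OCc3ccccc3)c(OCc3ccccc3)c(OCc3ccccc3)c1)C2 | intermediate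

11 | (2R,3R)-5-(benzyloxy)-7-hydroxy-8-[3,4,5-tris(benzyloxy)benzoyl]-2-[3,4,5-tris(benzyloxy)phenyl]chroman-3-yl 3,4,5-tris(benzyloxy)benzoate | O=C(c1cc(OCc3ccccc3)c(OCc3ccccc3)c(OCc3ccccc3)c1)c1c(O)cc(OCc3ccccc3)c2c1O[C@H](c1cc(OCc3ccccc3)c(OCc3ccccc3)c(OCc3ccccc3)c1)[C@H](OC(=O)c1cc(OCc3ccccc3)c(OCc3ccccc3)c(OCc3ccccc3)c1)C2 | intermediate

12 | (2R,3R)-5-(benzyloxy)-7-hydroxy-8-{hydroxy[3,4,5-tris(benzyloxy)phenyl]methyl}-2-[3,4,5-tris(benzyloxy)phenyl]chroman-3-yl 3,4,5-tris(benzyloxy)benzoate, both carbinol epimers | OC(c1cc(OCc3ccccc3)c(OCc3ccccc3)c(OCc3ccccc3)c1)c1c(O)cc(OCc3ccccc3)c2c1O[C@H](c1cc(OCc3ccccc3)c(OCc3ccccc3)c(OCc3ccccc3)c1)[C@H](OC(=O)c1cc(OCc3ccccc3)c(OCc3ccccc3)c(OCc3ccccc3)c1)C2 | intermediate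

13 | 1,3,5-tris(benzyloxy)benzene | c1ccc(COc2cc(OCc3ccccc3)cc(OCc3ccccc3)c2)cc1 | starting material

14 | N-[2,4,6-tris(benzyloxy)benzylidene]-N-methylmethanaminium chloride | C[N+](C)=Cc1c(OCc2ccccc2)cc(OCc2ccccc2)cc1OCc1ccccc1.[Cl-] | intermediate (not isolated)

15 | 2,4,6-tris(benzyloxy)benzaldehyde | O=Cc1c(OCc2ccccc2)cc(OCc2ccccc2)cc1OCc1ccccc1 | intermediate

16 | 4,4,5,5-tetramethyl-2-{(E)-2-[2,4,6-tris(benzyloxy)phenyl]ethenyl}-1,3,2-dioxaborolane | CC1(C)OB(/C=C/c2c(OCc3ccccc3)cc(OCc3ccccc3)cc2OCc2ccccc2)OC1(C)C | intermediate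

17 | potassium trifluoro{(E)-2-[2,4,6-tris(benzyloxy)phenyl]ethenyl}borate | [K+].F[B-](F)(F)/C=C/c1c(OCc2ccccc2)cc(OCc2ccccc2)cc1OCc1ccccc1 | intermediate

18 | (E)-2-[2,4,6-tris(benzyloxy)phenyl]ethenyl 3,4,5-tris(benzyloxy)benzoate | O=C(O/C=C/c1c(OCc2ccccc2)cc(OCc2ccccc2)cc1OCc1ccccc1)c1cc(OCc2ccccc2)c(OCc2ccccc2)c(OCc2ccccc2)c1 | intermediate

19 | ortho-quinone methide, (2R,3R)-5-(benzyloxy)-7-oxo-8-[(E)-3,4,5-tris(benzyloxy)benzylidene]-2-[3,4,5-tris(benzyloxy)phenyl]-3,4,7,8-tetrahydro-2H-chromen-3-yl 3,4,5-tris(benzyloxy)benzoate | O=C1C=C(OCc3ccccc3)C2=C(O[C@H](c4cc(OCc3ccccc3)c(OCc3ccccc3)c(OCc3ccccc3)c4)[C@H](OC(=O)c4cc(OCc3ccccc3)c(OCc3ccccc3)c(OCc3ccccc3)c4)C2)/C1=C\c1cc(OCc3ccccc3)c(OCc3ccccc3)c(OCc3ccccc3)c1 | intermediate (not isolated)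

20 | cycloadduct: the (2R,3R)-5-O-benzyl flavan 3-[tris(benzyloxy)benzoate] fused at O7/C8 to a second pyran ring O7–Cx–Ca–Cc–C8; Cx (R) bears the 2,4,6-tris(benzyloxy)phenyl ring A', Ca (S) the 3,4,5-tris(benzyloxy)benzoate, Cc (R) the 3,4,5-tris(benzyloxy)phenyl ring B'; Cx/Ca trans, Ca/Cc trans | O=C(O[C@H]4[C@H](c1cc(OCc3ccccc3)c(OCc3ccccc3)c(OCc3ccccc3)c1)c1c(O[C@@H]4c5c(OCc3ccccc3)cc(OCc3ccccc3)cc5OCc3ccccc3)cc(OCc3ccccc3)c2c1O[C@H](c1cc(OCc3ccccc3)c(OCc3ccccc3)c(OCc3ccccc3)c1)[C@H](OC(=O)c1cc(OCc3ccccc3)c(OCc3ccccc3)c(OCc3ccccc3)c1)C2)c1cc(OCc3ccccc3)c(OCc3ccccc3)c(OCc3ccccc3)c1 | intermediate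

21 | ring-opened Cx benzylic cation of 20 (O7–H free) as its trifluoroacetate ion pair | O=C(O[C@H]([CH+]c1c(OCc3ccccc3)cc(OCc3ccccc3)cc1OCc3ccccc3)[C@H](c1cc(OCc3ccccc3)c(OCc3ccccc3)c(OCc3ccccc3)c1)c1c(O)cc(OCc3ccccc3)c2c1O[C@H](c1cc(OCc3ccccc3)c(OCc3ccccc3)c(OCc3ccccc3)c1)[C@H](OC(=O)c1cc(OCc3ccccc3)c(OCc3ccccc3)c(OCc3ccccc3)c1)C2)c1cc(OCc3ccccc3)c(OCc3ccccc3)c(OCc3ccccc3)c1.[O-]C(=O)C(F)(F)F | intermediate (not isolated)

22 | (2R,3R)-5-(benzyloxy)-7-hydroxy-8-{(1R,2R)-2-{[3,4,5-tris(benzyloxy)benzoyl]oxy}-3-[2,4,6-tris(benzyloxy)phenyl]-1-[3,4,5-tris(benzyloxy)phenyl]propyl}-2-[3,4,5-tris(benzyloxy)phenyl]chroman-3-yl 3,4,5-tris(benzyloxy)benzoate | O=C(O[C@H](Cc1c(OCc3ccccc3)cc(OCc3ccccc3)cc1OCc3ccccc3)[C@H](c1cc(OCc3ccccc3)c(OCc3ccccc3)c(OCc3ccccc3)c1)c1c(O)cc(OCc3ccccc3)c2c1O[C@H](c1cc(OCc3ccccc3)c(OCc3ccccc3)c(OCc3ccccc3)c1)[C@H](OC(=O)c1cc(OCc3ccccc3)c(OCc3ccccc3)c(OCc3ccccc3)c1)C2)c1cc(OCc3ccccc3)c(OCc3ccccc3)c(OCc3ccccc3)c1 | intermediate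

23 | CNP0155034.2, (2R,3R)-5,7-dihydroxy-8-[(1R,2R)-2-(3,4,5-trihydroxybenzoyloxy)-1-(3,4,5-trihydroxyphenyl)-3-(2,4,6-trihydroxyphenyl)propyl]-2-(3,4,5-trihydroxyphenyl)chroman-3-yl 3,4,5-trihydroxybenzoate | O=C(O[C@H](Cc1c(O)cc(O)cc1O)[C@H](c1cc(O)c(O)c(O)c1)c1c(O)cc(O)c2c1O[C@H](c1cc(O)c(O)c(O)c1)[C@H](OC(=O)c1cc(O)c(O)c(O)c1)C2)c1cc(O)c(O)c(O)c1 | target

Total step count: 14. Longest linear sequence: 9 steps (steps 1, 2, 4, 5, 6, 7, 12, 13 and 14, from 1).

Steps most likely to fail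

Step 12. The quinone methide may be intercepted by aromatic carbon nucleophiles (the free positions of ring A' in 18, or C6 of a second molecule of 12) faster than by the acyloxy-bearing alkene carbon. The enol ester may also be hydrolysed by the water released, and facial control at Cc may be poor. The fallback makes the same two bonds one at a time by known chemistry and sets out from 12. Reaction of 12 with p-toluenesulfinic acid (CH2Cl2, rt) gives the stable quinone methide precursor (2R,3R)-5-(benzyloxy)-7-hydroxy-8-{(4-methylbenzenesulfonyl)[3,4,5-tris(benzyloxy)phenyl]methyl}-2-[3,4,5-tris(benzyloxy)phenyl]chroman-3-yl 3,4,5-tris(benzyloxy)benzoate F1. Acid 4 is alkylated (allyl bromide, K2CO3, DMF) to prop-2-enyl 3,4,5-tris(benzyloxy)benzoate F2, and Lemieux–Johnson cleavage (OsO4 cat., NaIO4, 2,6-lutidine, dioxane/H2O) gives 2-oxoethyl 3,4,5-tris(benzyloxy)benzoate F3. F1 and F3 are combined with (R)-α,α-diphenylprolinol trimethylsilyl ether (20 mol %, antipode chosen by analogy with enamine Michael additions) and NaHCO3 in CH2Cl2/H2O. The base releases quinone methide 19 from F1, and the enamine of F3 adds through its oxygen-bearing carbon to Cc. This enamine Michael addition to ortho-quinone methides is a known reaction type that gives 3,4-trans chroman-2-ols. O7 then closes onto the aldehyde to give the chroman-2-ol lactol F4, with Ca and Cc as in 20 and the anomeric Cx as a mixture. Friedel–Crafts C-arylation of F4 with arene 13 (BF3·OEt2, CH2Cl2, −40 °C) proceeds through the oxocarbenium ion, and participation of the neighbouring gallate carbonyl directs ring A' trans to the ester. The route is rejoined at 20.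

Step 13. Ionisation may not stay at O7–Cx: the flavan O1–C2 bond may open with epimerisation at C2. Cation 21 may also lose the Ca proton, which would erase Ca through an enol ester, or fragment back to quinone methide and enol ester before hydride arrives. The fallback sets out from 20 and traps the cation with a much better nucleophile at lower acidity. Benzyl mercaptan with catalytic ZnI2 (CH2Cl2, −20 °C) effects benzylic thiolysis, the reaction type used to degrade proanthocyanidins without opening flavan rings. It gives the ring-opened benzyl thioether of 22 carrying SCH2Ph on Cx (Cx epimers, O7–H free) F5. Reductive desulfurisation with nickel boride (Ni2B, made in the flask from NiCl2·6H2O and NaBH4, THF/MeOH, 0 °C) leaves benzyl ethers and esters alone and rejoins the route at 22.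

Step 11. The very electron-rich alkenyl borate may undergo protodeboronation or oxidative degradation before the C–O bond forms. The fallback sets out from 15 and reaches the enol ester by enolate O-acylation. Wittig methoxymethylenation of 15 ((methoxymethyl)triphenylphosphonium chloride, KOtBu, THF, 0 °C) gives 1,3,5-tris(benzyloxy)-2-(2-methoxyethenyl)benzene (E/Z) F6. Mild hydrolysis (aq. HCO2H, THF) gives [2,4,6-tris(benzyloxy)phenyl]acetaldehyde F7. Its potassium enolate (KN(SiMe3)2, THF, −78 °C) is O-acylated by 3,4,5-tris(benzyloxy)benzoyl chloride F8, made from acid 4 with oxalyl chloride and catalytic DMF. The E isomer is separated from the Z isomer on base-washed silica, the Z fraction being re-equilibrated with catalytic iodine, and the route is rejoined at 18.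

Further compounds

F1 | step 12 | (2R,3R)-5-(benzyloxy)-7-hydroxy-8-{(4-methylbenzenesulfonyl)[3,4,5-tris(benzyloxy)phenyl]methyl}-2-[3,4,5-tris(benzyloxy)phenyl]chroman-3-yl 3,4,5-tris(benzyloxy)benzoate (sulfone epimers) | Cc1ccc(cc1)S(=O)(=O)C(c1cc(OCc3ccccc3)c(OCc3ccccc3)c(OCc3ccccc3)c1)c1c(O)cc(OCc3ccccc3)c2c1O[C@H](c1cc(OCc3ccccc3)c(OCc3ccccc3)c(OCc3ccccc3)c1)[C@H](OC(=O)c1cc(OCc3ccccc3)c(OCc3ccccc3)c(OCc3ccccc3)c1)C2

F2 | step 12 | prop-2-enyl 3,4,5-tris(benzyloxy)benzoate | C=CCOC(=O)c1cc(OCc2ccccc2)c(OCc2ccccc2)c(OCc2ccccc2)c1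

F3 | step 12 | 2-oxoethyl 3,4,5-tris(benzyloxy)benzoate | O=CCOC(=O)c1cc(OCc2ccccc2)c(OCc2ccccc2)c(OCc2ccccc2)c1

F4 | step 12 | chroman-2-ol lactol: compound 20 with OH in place of ring A' on Cx (anomers; Ca and Cc as in 20) | O=C(O[C@H]4[C@H](c1cc(OCc3ccccc3)c(OCc3ccccc3)c(OCc3ccccc3)c1)c1c(OC4O)cc(OCc3ccccc3)c2c1O[C@H](c1cc(OCc3ccccc3)c(OCc3ccccc3)c(OCc3ccccc3)c1)[C@H](OC(=O)c1cc(OCc3ccccc3)c(OCc3ccccc3)c(OCc3ccccc3)c1)C2)c1cc(OCc3ccccc3)c(OCc3ccccc3)c(OCc3ccccc3)c1

F5 | step 13 | ring-opened benzyl thioether: compound 22 with SCH2Ph on Cx (Cx epimers) | O=C(O[C@H](C(SCc3ccccc3)c1c(OCc3ccccc3)cc(OCc3ccccc3)cc1OCc3ccccc3)[C@H](c1cc(OCc3ccccc3)c(OCc3ccccc3)c(OCc3ccccc3)c1)c1c(O)cc(OCc3ccccc3)c2c1O[C@H](c1cc(OCc3ccccc3)c(OCc3ccccc3)c(OCc3ccccc3)c1)[C@H](OC(=O)c1cc(OCc3ccccc3)c(OCc3ccccc3)c(OCc3ccccc3)c1)C2)c1cc(OCc3ccccc3)c(OCc3ccccc3)c(OCc3ccccc3)c1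

F6 | step 11 | 1,3,5-tris(benzyloxy)-2-(2-methoxyethenyl)benzene (E/Z mixture) | COC=Cc1c(OCc2ccccc2)cc(OCc2ccccc2)cc1OCc1ccccc1

F7 | step 11 | [2,4,6-tris(benzyloxy)phenyl]acetaldehyde | O=CCc1c(OCc2ccccc2)cc(OCc2ccccc2)cc1OCc1ccccc1

F8 | step 11 | 3,4,5-tris(benzyloxy)benzoyl chloride | O=C(Cl)c1cc(OCc2ccccc2)c(OCc2ccccc2)c(OCc2ccccc2)c1
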